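**Remark on the chemistry:** which enantiomer of the binaphthyl phosphoric acid gives R at C2' with a 2,6-disubstituted aryl aldimine cannot be assigned with certainty by analogy. The acid enantiomer is chosen to deliver 7; both are equally available, and the first run would show the sense.

## The problem

The target is a 5,7-dihydroxyflavone whose ring A carries an N-methylpiperidine at C6, between the two hydroxyls, joined through C2'. Ring A therefore has a single free position (C8), and the pyranone and the piperidine must be placed on a phloroglucinol nucleus in one defined arrangement. The only stereocentre is C2' (R); it is benzylic and α to nitrogen, and nothing else in the molecule can control it, so its configuration must come from a catalyst or reagent. The same centre is the fragile point: on a trioxygenated ring the C2'–N bond can ionise under acid, or open through a quinone methide when a free ortho or para hydroxyl accompanies a protonated amine, and reclosure gives racemic material. The three ring oxygens must be told apart: the one para to C2' has to become O1, because closure through an ortho oxygen gives the 8-substituted isomer, and hot mineral acid interconverts the two. The flavone enone would not survive hydride or hydrogenation steps, and free phenols would not survive an oxidant, so the pyranone must be built late and the hydroxyls released last. The enabling feature is that C2' is bonded both to ring A carbon C6 and to N1'. It can therefore be the carbon of an aryl aldimine, and N1' and C2' then need only the four carbons C3'–C6', which a 1-alkoxy-3-siloxybutadiene supplies.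

## Retrosynthesis

Target 19 is traced to its dimethyl ether 18 by cutting the two O–CH3 bonds at C5 and C7. Methyl ethers withstand every hydride, hydrogenation, oxidation and strong-base step before them, and they keep the two ortho oxygens distinct from the oxygen that becomes O1. The forward step must cleave both ethers cold and without protic acid.

Flavone 18 is opened at O1–C2 to the 1,3-diketone 17, and 17 is cut at C2–C3 into the hydroxy acetophenone 15 and benzoyl chloride 16. The neighbouring cut at O1–C8a would need a halogen on ring A. Here the single free hydroxyl of 15 fixes which oxygen closes the ring, so the piperidine must end at C6. The forward steps are an enolate C-benzoylation and an acid cyclodehydration.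

Ketone 15 is cut at the C4a–C4 aryl–acyl bond to phenol 13, through its acetate 14. The two open positions of 13 are equivalent by symmetry, so acylation has no regiochemical choice and the acetyl group must land next to the free para oxygen. The forward reaction has to acylate carbon in the presence of a basic amine and under mild conditions.

Phenol 13 comes from tosylate 12 by O–S cleavage, 12 from secondary amine 11 by cutting N–CH3, and 11 from the N-aryl piperidine 10 by cutting the N–aryl bond. The sulfonate marks the future O1 from the first step. A silyl ether would also do that, but the sulfonate withdraws electrons, so the ring is a poorer donor through the imine, hydride, hydrogenation and oxidation stages. The N-aryl group is the price of the key step, and its removal must be selective for the anisidine ring.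

Piperidine 10 is traced to enol triflate 9 and then to dihydropyridinone 7, through enolate 8. These steps remove the C4' oxygen and the C5'=C6' unsaturation. Trapping the enolate avoids a free 2-aryl-4-piperidone, which could lose its configuration by retro-Michael opening.

Dihydropyridinone 7 is cut at C2'–C3' and N1'–C6' into aldimine 4 and diene 5, through Mannich adduct 6. Cutting N1'–C2' or C4'–C5' instead would leave the stereocentre to a separate operation. This cut removes the ring and the stereocentre together and leaves two flat, achiral partners. The forward reaction must deliver one face of the imine and close the ring at nitrogen.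

Aldimine 4 is cut at C=N into aldehyde 2 and 4-methoxyaniline 3, and 2 is cut at O–S back to commercial aldehyde 1.

## Roads not taken

Alternative 1: The cut is N1'–C2'. Racemic carbinol A1, with a methyl carbamate on a five-carbon tether, would dehydrate under a chiral phosphoric acid to an ortho-quinone methide, and the carbamate nitrogen would add to the methide carbon in a 6-exo-trig closure to give carbamate A2.
- Merits: it is stereoconvergent, it needs no N-aryl group and so no oxidative dearylation, and the carbamate of A2 could be reduced directly to the N-methyl group. In these respects it is better than the chosen plan.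
- Weak points: the ring of A1 is so electron-rich that it can ionise without the catalyst, which opens a racemic background path. A2 keeps two free ortho hydroxyls and can re-ionise under the same acid. A2 also has the oxygen pattern the wrong way round for the pyranone (ortho oxygens free, para oxygen blocked), so reprotection steps would follow.
- Comparison: the chosen plan offers a closer precedent, a product (7) that is configurationally inert under the catalyst, and oxygen differentiation fixed from step 1.

Alternative 2: The cut is O1–C8a. The enol oxygen of bromo diketone A3 would displace the ortho bromine under monovalent copper catalysis (CuI, diamine ligand, base) to give flavone A4, which is the same compound as 18.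
- Merits: the position of the bromine fixes the regiochemistry, no free para-phenol and no Lewis-acid acylation of an electron-rich phenolic amine are needed, and this is a real advantage over steps 8 and 9.
- Weak points: it says nothing about C2', which must still be set by another method. The bromine would have to survive a hydride step, a hydrogenation over platinum and an oxidation. The closure needs base and heat on a substrate that can bind copper through its amine.
- Comparison: it is a tactic for ring C, not a rival for the stereocentre, and could be grafted onto the chosen key step. The chosen plan offers a metal-free annulation with precedent on amine-bearing phloroglucinol ethers and no halogen to carry through two reductions.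

Alternative 3: The cut is C4'=C5'. The ammonium salt of diallylic amine A5 would undergo ring-closing metathesis with the second-generation Grubbs catalyst (H2IMes)(PCy3)Cl2Ru=CHPh to give tetrahydropyridine A6.
- Merits: the N-methyl group is present from the start, there is no ketone to remove, and one hydrogenation of A6 would saturate the ring and free the para-phenol together. After ring closure this road is shorter than the chosen one, which pays three steps for deoxygenation and dearylation.
- Weak points: metathesis creates no stereocentre, so C2' of A5 must come from an auxiliary-controlled allylation with stoichiometric chirality, followed by two N-alkylations of a hindered benzylic amine.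
- Comparison: the chosen plan builds ring and stereocentre in one catalytic step from three commercial, achiral components.

Key step: step 3

## Route

Step 1
Reactants: 1 hydroxy aldehyde 4-hydroxy-2,6-dimethoxybenzaldehyde
Product: 2 aldehyde tosylate 4-formyl-3,5-dimethoxyphenyl 4-methylbenzenesulfonate
Conditions: TsCl, Et3N, DMAP (cat.), CH2Cl2, 0 °C to rt
Reagents that add atoms: 4-methylbenzenesulfonyl chloride, Cc1ccc(cc1)S(Cl)(=O)=O
Why: O-Sulfonylation of a phenol; the phenol para to the formyl group is acidic and the aldehyde is untouched. The tosylate is preferred to a silyl ether because its electron withdrawal makes the derived imine more electrophilic and the later benzylic amine less prone to ionisation and ring oxidation.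

Step 2
Reactants: 2 aldehyde tosylate 4-formyl-3,5-dimethoxyphenyl 4-methylbenzenesulfonate; 3 amine 4-methoxyaniline
Product: 4 aldimine 3,5-dimethoxy-4-[(E)-(4-methoxyphenylimino)methyl]phenyl 4-methylbenzenesulfonate
Conditions: 4 Å molecular sieves, toluene, 60 °C
Reagents that add atoms: none
Why: Imine condensation driven by removal of water; the aldehyde cannot enolise and the E isomer is the only stable geometry of an N-aryl aryl aldimine.

Step 3
Reactants: 4 aldimine 3,5-dimethoxy-4-[(E)-(4-methoxyphenylimino)methyl]phenyl 4-methylbenzenesulfonate; 5 diene (E)-1-methoxy-3-(trimethylsilyloxy)buta-1,3-diene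
Product: 7 dihydropyridinone 3,5-dimethoxy-4-[(2R)-1-(4-methoxyphenyl)-4-oxo-1,2,3,4-tetrahydropyridin-2-yl]phenyl 4-methylbenzenesulfonate, via Mannich adduct 6 (not isolated)
Conditions: the enantiomer of 3,3'-bis(2,4,6-triisopropylphenyl)-1,1'-binaphthyl-2,2'-diyl hydrogen phosphate (10 mol%) that gives R at C2', AcOH (1.2 equiv), 5 (2.5 equiv), toluene, −78 to −40 °C; then 1 M aq. HCl, THF, 0 °C
Reagents that add atoms: none
Why: The phosphoric acid protonates imine 4 to a hydrogen-bonded chiral ion pair, and the CH2 terminus of diene 5 adds to the iminium carbon (vinylogous Mukaiyama–Mannich step), forming C2'–C3' and, after silyl transfer to acetic acid, the β-amino enone 6. The anilino nitrogen of 6 then adds to the methoxy-bearing enone carbon in a 6-endo-trig closure and methanol is expelled, forming N1'–C6' and the vinylogous amide 7; the brief acid treatment completes this closure. The closest known reaction type is the chiral Brønsted acid catalysed aza-Diels–Alder (Mannich–Michael) reaction of N-aryl aryl aldimines with 1-alkoxy-3-siloxybutadienes, in which acetic acid turns the catalyst over. The single new stereocentre C2' is set in the Mannich step by the chiral phosphate, whose triisopropylphenyl groups shield one face of the bound E-iminium ion; no substrate element contributes. The step needs face selectivity, which rests on the catalyst, and regioselectivity (attack by the diene terminus, closure at nitrogen), which rests on the polarity of the diene. The substrate helps in three ways: the imine cannot enolise, the para tosylate offsets the donor effect of the two ortho methoxy groups at the iminium carbon, and the product cannot reopen by retro-Michael reaction, so the configuration once set is kept.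

Step 4
Reactants: 7 dihydropyridinone 3,5-dimethoxy-4-[(2R)-1-(4-methoxyphenyl)-4-oxo-1,2,3,4-tetrahydropyridin-2-yl]phenyl 4-methylbenzenesulfonate
Product: 9 enol triflate (2R)-2-[2,6-dimethoxy-4-(tosyloxy)phenyl]-1-(4-methoxyphenyl)-1,2,3,6-tetrahydropyridin-4-yl trifluoromethanesulfonate, via lithium enolate 8 (not isolated)
Conditions: LiBH(s-Bu)3, THF, −78 °C; then PhNTf2, −78 to 0 °C
Reagents that add atoms: N-phenyl-bis(trifluoromethanesulfonimide), FC(F)(F)S(=O)(=O)N(c1ccccc1)S(=O)(=O)C(F)(F)F
Why: Conjugate hydride reduction of the vinylogous amide by the bulky borohydride, followed by O-triflation of the regiodefined enolate 8, as established for 2,3-dihydro-4-pyridones. The enolate is trapped cold, so no free 4-piperidone that could racemise at C2' by retro-Michael opening is formed; C2' is not touched.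

Step 5
Reactants: 9 enol triflate (2R)-2-[2,6-dimethoxy-4-(tosyloxy)phenyl]-1-(4-methoxyphenyl)-1,2,3,6-tetrahydropyridin-4-yl trifluoromethanesulfonate
Product: 10 N-aryl piperidine 3,5-dimethoxy-4-[(2R)-1-(4-methoxyphenyl)piperidin-2-yl]phenyl 4-methylbenzenesulfonate
Conditions: H2 (1 atm), 5% Pt/C, Li2CO3, EtOAc, rt
Reagents that add atoms: none
Why: Catalytic hydrogenation of an enol triflate to the methylene compound (C–O hydrogenolysis and alkene saturation), with Li2CO3 taking up the triflic acid. Platinum is chosen over palladium to spare the benzylic C2'–N bond, and aryl sulfonates are inert under these conditions.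

Step 6
Reactants: 10 N-aryl piperidine 3,5-dimethoxy-4-[(2R)-1-(4-methoxyphenyl)piperidin-2-yl]phenyl 4-methylbenzenesulfonate
Product: 11 secondary amine 3,5-dimethoxy-4-[(2R)-piperidin-2-yl]phenyl 4-methylbenzenesulfonate
Conditions: (NH4)2Ce(NO3)6 (2.5 equiv), MeCN/H2O, 0 °C; acidic aqueous phase washed with EtOAc, then aq. Na2CO3
Reagents that add atoms: none
Why: Oxidative N-dearylation of a 4-methoxyphenyl amine by tetravalent cerium: two one-electron oxidations give the quinone iminium ion, which water hydrolyses to the secondary amine. The dialkylanisidine is oxidised far more easily than the sulfonyloxy-dimethoxybenzene ring, which the tosylate deactivates further.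

Step 7
Reactants: 11 secondary amine 3,5-dimethoxy-4-[(2R)-piperidin-2-yl]phenyl 4-methylbenzenesulfonate
Product: 12 N-methyl piperidine 3,5-dimethoxy-4-[(2R)-1-methylpiperidin-2-yl]phenyl 4-methylbenzenesulfonate
Conditions: aq. HCHO, NaBH(OAc)3, ClCH2CH2Cl, rt
Reagents that add atoms: formaldehyde, C=O
Why: Reductive amination of a secondary amine with formaldehyde and an acyloxyborohydride; the sulfonate and the stereocentre are not affected and no hot acid is involved.

Step 8
Reactants: 12 N-methyl piperidine 3,5-dimethoxy-4-[(2R)-1-methylpiperidin-2-yl]phenyl 4-methylbenzenesulfonate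
Product: 13 phenol 3,5-dimethoxy-4-[(2R)-1-methylpiperidin-2-yl]phenol
Conditions: KOH, H2O/1,4-dioxane, 80 °C; then aq. NH4Cl to pH 9
Reagents that add atoms: none
Why: Alkaline hydrolysis of an aryl sulfonate by attack of hydroxide at sulfur; the alcohol-free medium avoids an alkyl tosylate that could re-alkylate the phenoxide or the amine. In base the product is a phenoxide beside an unprotonated amine, which has no path to a quinone methide.

Step 9
Reactants: 13 phenol 3,5-dimethoxy-4-[(2R)-1-methylpiperidin-2-yl]phenol
Product: 15 hydroxy acetophenone 1-{6-hydroxy-2,4-dimethoxy-3-[(2R)-1-methylpiperidin-2-yl]phenyl}ethan-1-one, via aryl acetate 14 (not isolated)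
Conditions: Ac2O, BF3·OEt2, CH2Cl2, 0 to 40 °C; then aq. NaOAc, MeOH, rt
Reagents that add atoms: acetic anhydride, CC(=O)OC(C)=O
Why: O-Acetylation followed by a boron trifluoride-mediated Fries rearrangement (Friedel–Crafts C-acylation), as used for 3,5-dimethoxyphenol and for amine-bearing phloroglucinol ethers. The two open ring positions of 13 are equivalent, so the acetyl group can only arrive next to the oxygen that becomes O1, and the amine is tied up as its boron trifluoride adduct.

Step 10
Reactants: 15 hydroxy acetophenone 1-{6-hydroxy-2,4-dimethoxy-3-[(2R)-1-methylpiperidin-2-yl]phenyl}ethan-1-one; 16 benzoyl chloride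
Product: 17 diketone 1-{6-hydroxy-2,4-dimethoxy-3-[(2R)-1-methylpiperidin-2-yl]phenyl}-3-phenylpropane-1,3-dione
Conditions: LiN(SiMe3)2 (4 equiv), THF, −78 to −20 °C; then 16, −78 °C to rt
Reagents that add atoms: none
Why: Claisen-type C-benzoylation of the ketone enolate in the presence of the phenoxide, the excess-base variant of the Baker–Venkataraman route to 1,3-diketones; phenol, methyl ketone and product each consume one equivalent of base.

Step 11
Reactants: 17 diketone 1-{6-hydroxy-2,4-dimethoxy-3-[(2R)-1-methylpiperidin-2-yl]phenyl}-3-phenylpropane-1,3-dione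
Product: 18 flavone dimethyl ether 5,7-dimethoxy-6-[(2R)-1-methylpiperidin-2-yl]-2-phenyl-4H-chromen-4-one
Conditions: H2SO4 (cat.), AcOH, 60 °C
Reagents that add atoms: none
Why: Acid-catalysed cyclodehydration of a 2-hydroxyaryl 1,3-diketone to the flavone. Only one hydroxyl is free, so O1 can only be the former para oxygen and the piperidine ends at C6; the acylated ring is a poorer donor, so C2' should be safe.

Step 12
Reactants: 18 flavone dimethyl ether 5,7-dimethoxy-6-[(2R)-1-methylpiperidin-2-yl]-2-phenyl-4H-chromen-4-one
Product: 19 target 5,7-dihydroxy-6-[(2R)-1-methylpiperidin-2-yl]-2-phenyl-4H-chromen-4-one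
Conditions: BBr3 (6 equiv), CH2Cl2, −78 °C to rt; then MeOH, aq. NaHCO3, below 25 °C
Reagents that add atoms: none
Why: Lewis acid cleavage of aryl methyl ethers; the C5 ether is activated by chelation to the C4 carbonyl and the C7 ether should follow at room temperature. The cold, non-protic medium avoids the ring opening that interconverts 6- and 8-substituted 5,7-dihydroxyflavones in hot mineral acid (Wessely–Moser rearrangement).

## Compound list

1 | 4-hydroxy-2,6-dimethoxybenzaldehyde | COc1cc(O)cc(OC)c1C=O | starting material
2 | 4-formyl-3,5-dimethoxyphenyl 4-methylbenzenesulfonate | COc1cc(OS(=O)(=O)c2ccc(C)cc2)cc(OC)c1C=O | intermediate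
3 | 4-methoxyaniline | COc1ccc(N)cc1 | starting material
4 | 3,5-dimethoxy-4-[(E)-(4-methoxyphenylimino)methyl]phenyl 4-methylbenzenesulfonate | COc1ccc(cc1)/N=C/c1c(OC)cc(OS(=O)(=O)c2ccc(C)cc2)cc1OC | intermediate
5 | (E)-1-methoxy-3-(trimethylsilyloxy)buta-1,3-diene | CO/C=C/C(=C)O[Si](C)(C)C | starting material
6 | 4-[(1R,4E)-5-methoxy-1-(4-methoxyanilino)-3-oxopent-4-en-1-yl]-3,5-dimethoxyphenyl 4-methylbenzenesulfonate | CO/C=C/C(=O)C[C@@H](Nc1ccc(OC)cc1)c1c(OC)cc(OS(=O)(=O)c2ccc(C)cc2)cc1OC | intermediate (not isolated)
7 | 3,5-dimethoxy-4-[(2R)-1-(4-methoxyphenyl)-4-oxo-1,2,3,4-tetrahydropyridin-2-yl]phenyl 4-methylbenzenesulfonate | COc1ccc(cc1)N1C=CC(=O)C[C@@H]1c1c(OC)cc(OS(=O)(=O)c2ccc(C)cc2)cc1OC | intermediate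
8 | lithium (2R)-2-[2,6-dimethoxy-4-(tosyloxy)phenyl]-1-(4-methoxyphenyl)-1,2,3,6-tetrahydropyridin-4-olate | [Li+].COc1ccc(cc1)N1CC=C([O-])C[C@@H]1c1c(OC)cc(OS(=O)(=O)c2ccc(C)cc2)cc1OC | intermediate (not isolated)
9 | (2R)-2-[2,6-dimethoxy-4-(tosyloxy)phenyl]-1-(4-methoxyphenyl)-1,2,3,6-tetrahydropyridin-4-yl trifluoromethanesulfonate | COc1ccc(cc1)N1CC=C(OS(=O)(=O)C(F)(F)F)C[C@@H]1c1c(OC)cc(OS(=O)(=O)c2ccc(C)cc2)cc1OC | intermediate
10 | 3,5-dimethoxy-4-[(2R)-1-(4-methoxyphenyl)piperidin-2-yl]phenyl 4-methylbenzenesulfonate | COc1ccc(cc1)N1CCCC[C@@H]1c1c(OC)cc(OS(=O)(=O)c2ccc(C)cc2)cc1OC | intermediate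
11 | 3,5-dimethoxy-4-[(2R)-piperidin-2-yl]phenyl 4-methylbenzenesulfonate | N1CCCC[C@@H]1c1c(OC)cc(OS(=O)(=O)c2ccc(C)cc2)cc1OC | intermediate
12 | 3,5-dimethoxy-4-[(2R)-1-methylpiperidin-2-yl]phenyl 4-methylbenzenesulfonate | CN1CCCC[C@@H]1c1c(OC)cc(OS(=O)(=O)c2ccc(C)cc2)cc1OC | intermediate
13 | 3,5-dimethoxy-4-[(2R)-1-methylpiperidin-2-yl]phenol | CN1CCCC[C@@H]1c1c(OC)cc(O)cc1OC | intermediate
14 | 3,5-dimethoxy-4-[(2R)-1-methylpiperidin-2-yl]phenyl acetate | CN1CCCC[C@@H]1c1c(OC)cc(OC(C)=O)cc1OC | intermediate (not isolated)
15 | 1-{6-hydroxy-2,4-dimethoxy-3-[(2R)-1-methylpiperidin-2-yl]phenyl}ethan-1-one | CN1CCCC[C@@H]1c1c(OC)cc(O)c(C(C)=O)c1OC | intermediate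
16 | benzoyl chloride | O=C(Cl)c1ccccc1 | starting material
17 | 1-{6-hydroxy-2,4-dimethoxy-3-[(2R)-1-methylpiperidin-2-yl]phenyl}-3-phenylpropane-1,3-dione | CN1CCCC[C@@H]1c1c(OC)cc(O)c(C(=O)CC(=O)c2ccccc2)c1OC | intermediate
18 | 5,7-dimethoxy-6-[(2R)-1-methylpiperidin-2-yl]-2-phenyl-4H-chromen-4-one | CN1CCCC[C@@H]1c1c(OC)cc2oc(-c3ccccc3)cc(=O)c2c1OC | intermediate
19 | 5,7-dihydroxy-6-[(2R)-1-methylpiperidin-2-yl]-2-phenyl-4H-chromen-4-one | CN1CCCC[C@@H]1c1c(O)cc2oc(-c3ccccc3)cc(=O)c2c1O | target

## Step count and risks

Total steps: 12. Longest linear sequence: 12 steps (1 to 19).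

**Step 3 (key step).**
- Risk: slow Mannich addition and poor facial selectivity. The two ortho substituents twist and crowd the iminium carbon, and an internal N–H···OMe hydrogen bond may loosen the contact with the phosphate. If the addition is slow, protodesilylation of the diene by acetic acid takes over.
- Fallback, from 2 back to 11 (replacing steps 2 to 6): condensation of 2 with (S)-2-methylpropane-2-sulfinamide and Ti(OEt)4 should give the sulfinyl imine F1. Addition of 4-chlorobutylmagnesium bromide in CH2Cl2 at −48 °C should give the sulfinamide F2, with R at carbon expected from the closed chair transition state. HCl in MeOH removes the sulfinyl group to give the amino chloride F3, which closes by 6-exo-tet N-alkylation (K2CO3, NaI, MeCN) to 11. Control here comes from a stoichiometric auxiliary, and the ring is closed at N1'–C6' only.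

**Step 4.**
- Risk: sluggish or 1,2-selective hydride delivery, because donation from nitrogen lowers the electrophilicity of C6', or incomplete sulfonylation of the boron-bound enolate.
- Fallback, from 7 back to 9: the polarity is reversed. O-Triflation of 7 with Tf2O and 2,6-di-tert-butyl-4-methylpyridine in CH2Cl2 at −78 °C should give the 4-triflyloxy-2,3-dihydropyridinium triflate F4. NaBH4 then adds hydride to the iminium carbon C6' and gives 9.

**Step 6.**
- Risk: loss of an α-proton from the aminium radical cation (oxidation at C2' or C6' instead of dearylation), acid-promoted ionisation of the benzylic C–N bond with erosion of enantiomeric purity, or addition of the liberated amine to the quinone by-product.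
- Fallback, from 7 back to 12: the aryl group is removed at the vinylogous amide stage, where nitrogen behaves like the nitrogen of an N-aryl lactam. (NH4)2Ce(NO3)6 on 7 should give the N–H dihydropyridinone F5, and NaH with MeI the N-methyl dihydropyridinone F6. LiBH(s-Bu)3 then PhNTf2 gives the enol triflate F7, and H2 over Pt/C with Li2CO3 gives 12.

**Step 9.**
- Risk: Lewis-acid-assisted ionisation of the benzylic C–N bond before the ring is acylated (racemisation), or further loss of the methyl ether flanked by acetyl and piperidine. The latter would free a second ortho hydroxyl and destroy the regiocontrol of step 11.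
- Fallback, from 13 back to 15: directed ortho-metalation in place of electrophilic acylation. NaH and MOMCl give the methoxymethyl ether F8. s-BuLi/TMEDA at −78 °C lithiates the position between the two oxygen substituents, and N-methoxy-N-methylacetamide gives the ketone F9. HCl in MeOH at rt removes the acetal and gives 15.

**Step 12.**
- Risk: incomplete cleavage of the hindered C7 ether next to the piperidine, or loss of configurational purity in the product, whose free ortho hydroxyls open a quinone methide path once the amine is protonated and the mixture is warmed.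
- Fallback, from 18 back to 19: two cleavages by different mechanisms. BCl3 at −78 to 0 °C should remove only the chelated C5 methyl and give the monomethyl ether F10. Sodium ethanethiolate in DMF then removes the C7 methyl by SN2 attack, under basic conditions in which the amine is not a leaving group, and gives 19.

## Further compounds

F1 | step 3 | 3,5-dimethoxy-4-{(E)-[(S)-tert-butylsulfinylimino]methyl}phenyl 4-methylbenzenesulfonate | CC(C)(C)[S@](=O)/N=C/c1c(OC)cc(OS(=O)(=O)c2ccc(C)cc2)cc1OC
F2 | step 3 | 4-{(1R)-5-chloro-1-[(S)-tert-butylsulfinylamino]pentyl}-3,5-dimethoxyphenyl 4-methylbenzenesulfonate | CC(C)(C)[S@](=O)N[C@H](CCCCCl)c1c(OC)cc(OS(=O)(=O)c2ccc(C)cc2)cc1OC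
F3 | step 3 | 4-[(1R)-1-amino-5-chloropentyl]-3,5-dimethoxyphenyl 4-methylbenzenesulfonate | N[C@H](CCCCCl)c1c(OC)cc(OS(=O)(=O)c2ccc(C)cc2)cc1OC
F4 | step 4 | (2R)-2-[2,6-dimethoxy-4-(tosyloxy)phenyl]-1-(4-methoxyphenyl)-4-(trifluoromethanesulfonyloxy)-2,3-dihydropyridin-1-ium trifluoromethanesulfonate | COc1ccc(cc1)[N+]1=CC=C(OS(=O)(=O)C(F)(F)F)C[C@@H]1c1c(OC)cc(OS(=O)(=O)c2ccc(C)cc2)cc1OC.[O-]S(=O)(=O)C(F)(F)F
F5 | step 6 | 3,5-dimethoxy-4-[(2R)-4-oxo-1,2,3,4-tetrahydropyridin-2-yl]phenyl 4-methylbenzenesulfonate | N1C=CC(=O)C[C@@H]1c1c(OC)cc(OS(=O)(=O)c2ccc(C)cc2)cc1OC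
F6 | step 6 | 3,5-dimethoxy-4-[(2R)-1-methyl-4-oxo-1,2,3,4-tetrahydropyridin-2-yl]phenyl 4-methylbenzenesulfonate | CN1C=CC(=O)C[C@@H]1c1c(OC)cc(OS(=O)(=O)c2ccc(C)cc2)cc1OC
F7 | step 6 | (2R)-2-[2,6-dimethoxy-4-(tosyloxy)phenyl]-1-methyl-1,2,3,6-tetrahydropyridin-4-yl trifluoromethanesulfonate | CN1CC=C(OS(=O)(=O)C(F)(F)F)C[C@@H]1c1c(OC)cc(OS(=O)(=O)c2ccc(C)cc2)cc1OC
F8 | step 9 | (2R)-2-[2,6-dimethoxy-4-(methoxymethoxy)phenyl]-1-methylpiperidine | CN1CCCC[C@@H]1c1c(OC)cc(OCOC)cc1OC
F9 | step 9 | 1-{2,4-dimethoxy-6-(methoxymethoxy)-3-[(2R)-1-methylpiperidin-2-yl]phenyl}ethan-1-one | CN1CCCC[C@@H]1c1c(OC)cc(OCOC)c(C(C)=O)c1OC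
F10 | step 12 | 5-hydroxy-7-methoxy-6-[(2R)-1-methylpiperidin-2-yl]-2-phenyl-4H-chromen-4-one | CN1CCCC[C@@H]1c1c(OC)cc2oc(-c3ccccc3)cc(=O)c2c1O
A1 | alternative 1 | methyl N-[5-(4-benzyloxy-2,6-dihydroxyphenyl)-5-hydroxypentyl]carbamate (racemic) | COC(=O)NCCCCC(O)c1c(O)cc(OCc2ccccc2)cc1O
A2 | alternative 1 | methyl (R)-2-(4-benzyloxy-2,6-dihydroxyphenyl)piperidine-1-carboxylate | COC(=O)N1CCCC[C@@H]1c1c(O)cc(OCc2ccccc2)cc1O
A3 | alternative 2 | 1-{6-bromo-2,4-dimethoxy-3-[(2R)-1-methylpiperidin-2-yl]phenyl}-3-phenylpropane-1,3-dione | CN1CCCC[C@@H]1c1c(OC)cc(Br)c(C(=O)CC(=O)c2ccccc2)c1OC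
A4 | alternative 2 | (R)-5,7-dimethoxy-6-(1-methylpiperidin-2-yl)-2-phenyl-4H-chromen-4-one | CN1CCCC[C@@H]1c1c(OC)cc2oc(-c3ccccc3)cc(=O)c2c1OC
A5 | alternative 3 | (R)-N-allyl-1-[4-(benzyloxy)-2,6-dimethoxyphenyl]-N-methylbut-3-en-1-amine | C=CCN(C)[C@H](CC=C)c1c(OC)cc(OCc2ccccc2)cc1OC
A6 | alternative 3 | (R)-2-[4-(benzyloxy)-2,6-dimethoxyphenyl]-1-methyl-1,2,3,6-tetrahydropyridine | CN1CC=CC[C@@H]1c1c(OC)cc(OCc2ccccc2)cc1OC
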